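**Plan**

1. Numbering: benzofuran numbering O1, C2, C3, C3a, C4 to C7, C7a; C1' is the side-chain carbonyl carbon. Retrosynthetic cuts, in order: silyl groups, the C1' ketone (back to a carbinol) and the aryl ester (back to an aryl bromide); both ring alkenes C7a=C3a and C4=C5 at once; the enol ether CH2 (back to an ester O1–C7a); the ester bond (alcohol plus β-lactone); C7–C1' (aldol) and C3–C3a (epoxide opening).
2. Enabling feature: the diene C7a=C3a–C4=C5 spans the fusion of the dihydrofuran ring (O1, C2, C3, C3a, C7a) and the cyclohexadiene ring (C3a, C4, C5, C6, C7, C7a). Its central bond C3a–C4, with OMe on C4, is the trace of an ynol ether; C7a is an acyl carbon and C5 a vinyl carbon. One ruthenium carbene can therefore travel from C7a to C4 and leave at C5, closing the furan first and the carbocycle second from an open chain.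
3. Forward: fragment 1 (aryl, C3, C2, CMe2OH, methoxyalkyne; 5 steps) and fragment 2 (C5 to C7 with the C1' chain, as a β-lactone; 3 steps) are joined by alkoxide opening of the lactone. Ester methylenation gives the dienyne, the cascade closes both rings, then ArBr becomes ArCO2Me, C1' is oxidised and the silyl groups are removed.
4. Stereochemistry: C2 and C3 come from Jacobsen epoxidation of a Z-cinnamate and SN2 opening of the cis-epoxide at the benzylic carbon (trans-2,3 pattern). C6 comes from ethyl (3S)-3-hydroxypent-4-enoate, C7 from the trans-selective aldol of the β-lactone enolate. The cascade forms no stereocentre.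
5. Helpers: C1' is held as a silylated carbinol (a ketone would be methylenated and would pull the enol ether into conjugation). The benzoate is held as ArBr (a second ester would also be methylenated). The β-lactone is a temporary ring that fixes C7 and activates the acyl group. All are converted in steps 13 to 16.

Key step: step 12

Assumption: ethyl (3S)-3-hydroxypent-4-enoate is taken as a purchasable single enantiomer (otherwise one lipase resolution of the racemic ester); the two C1' epimers formed in step 8 are carried as a mixture because this centre becomes the ketone in step 15.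

**Route**

Step 1
Reactants: 1 5-bromo-2-hydroxybenzaldehyde; 2 chlorotri(propan-2-yl)silane
Product: 3 5-bromo-2-[(triisopropylsilyl)oxy]benzaldehyde
Conditions: 2 (1.1 equiv), imidazole, DMF, rt
Reagents that add atoms: chlorotri(propan-2-yl)silane (2), CC(C)[Si](Cl)(C(C)C)C(C)C
Why: Silylation of a phenol with a silyl chloride and imidazole; the bulky aryl silyl ether should survive the bases, organometallics and oxidants of steps 2 to 15 and leave with fluoride in step 16.

Step 2
Reactants: 3 5-bromo-2-[(triisopropylsilyl)oxy]benzaldehyde; 4 methyl 2-[bis(2,2,2-trifluoroethoxy)phosphoryl]acetate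
Product: 5 methyl (2Z)-3-{5-bromo-2-[(triisopropylsilyl)oxy]phenyl}prop-2-enoate
Conditions: 4, KN(SiMe3)2, 18-crown-6, THF, −78 °C
Reagents that add atoms: methyl 2-[bis(2,2,2-trifluoroethoxy)phosphoryl]acetate (4), COC(=O)CP(=O)(OCC(F)(F)F)OCC(F)(F)F
Why: Still–Gennari variant of the Horner–Wadsworth–Emmons olefination, in which the electron-poor phosphonate makes elimination from the first-formed adduct fast and so should give the Z-enoate needed for a cis-epoxide.

Step 3
Reactants: 5 methyl (2Z)-3-{5-bromo-2-[(triisopropylsilyl)oxy]phenyl}prop-2-enoate; 6 sodium hypochlorite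
Product: 7 methyl (2R,3R)-3-{5-bromo-2-[(triisopropylsilyl)oxy]phenyl}oxirane-2-carboxylate (cis-glycidate)
Conditions: (R,R)-Jacobsen catalyst chloro[(R,R)-N,N'-bis(3,5-di-tert-butylsalicylidene)cyclohexane-1,2-diaminato]manganese (6 mol %), 4-phenylpyridine N-oxide (25 mol %), NaOCl (aq, pH 11.3), CH2Cl2, 0 °C
Reagents that add atoms: sodium hypochlorite (6), [Na+].[O-]Cl
Why: Jacobsen–Katsuki epoxidation of a cis-cinnamate ester, for which the (R,R)-salen manganese oxo species should deliver oxygen to one enantioface and give the (2R,3R)-cis-glycidate, fixing C2 and the configuration from which C3 is later derived.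

Step 4
Reactants: 7 methyl (2R,3R)-3-{5-bromo-2-[(triisopropylsilyl)oxy]phenyl}oxirane-2-carboxylate; 8 methylmagnesium bromide
Product: 9 2-[(2R,3R)-3-{5-bromo-2-[(triisopropylsilyl)oxy]phenyl}oxiran-2-yl]propan-2-ol
Conditions: MeMgBr (2.5 equiv), THF, −78 → −20 °C; aq. NH4Cl
Reagents that add atoms: methylmagnesium bromide (8), C[Mg]Br
Why: Double Grignard addition to the ester gives the tertiary carbinol, the epoxide being left intact at low temperature and neither stereocentre being touched.

Step 5
Reactants: 9 2-[(2R,3R)-3-{5-bromo-2-[(triisopropylsilyl)oxy]phenyl}oxiran-2-yl]propan-2-ol; 10 2-chloro-1,1-dimethoxyethane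
Product: 11 (3R,4S)-4-{5-bromo-2-[(triisopropylsilyl)oxy]phenyl}-6-methoxy-2-methylhex-5-yne-2,3-diol
Conditions: 10, LiNEt2 (3 equiv per 10), THF, 0 °C; Et2AlCl, toluene, 0 °C (gives Et2AlC≡COMe, 3.5 equiv); then 9, 0 °C → rt; aq. potassium sodium tartrate
Reagents that add atoms: diethyl(methoxyethynyl)alane, CC[Al](CC)C#COC, made in the flask from 2-chloro-1,1-dimethoxyethane (10), COC(CCl)OC
Why: Alkynylalane opening of a 2,3-epoxy alcohol, which goes at the carbon remote from the aluminium alkoxide (here also the benzylic one) by SN2 attack with inversion, so the cis-epoxide should give the (3R,4S) diol that maps onto the trans C2/C3 pattern of the target.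

Step 6
Reactants: 12 ethyl (3S)-3-hydroxypent-4-enoate; 13 lithium hydroxide
Product: 14 (3S)-3-hydroxypent-4-enoic acid
Conditions: LiOH·H2O, THF–H2O, 0 °C; then 1 M HCl to pH 3
Reagents that add atoms: lithium hydroxide (13), [Li+].[OH-]
Why: Ester saponification at 0 °C, mild enough to avoid retro-aldol cleavage or dehydration of the β-hydroxy acid, with the carbinol centre untouched.

Step 7
Reactants: 14 (3S)-3-hydroxypent-4-enoic acid
Product: 15 (4S)-4-ethenyloxetan-2-one
Conditions: PhSO2Cl, pyridine, 0 °C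
Reagents that add atoms: none
Why: β-Lactonisation of a β-hydroxy acid by carboxyl activation with a sulfonyl chloride in pyridine, in which the hydroxyl oxygen attacks the mixed anhydride so that the C–O bond at the stereocentre is not broken and the configuration is retained.

Step 8
Reactants: 15 (4S)-4-ethenyloxetan-2-one; 16 3-phenylpropanal; 17 triethylsilyl trifluoromethanesulfonate
Product: 19 (3S,4R)-4-ethenyl-3-[(1RS)-3-phenyl-1-(triethylsilyloxy)propyl]oxetan-2-one, via lithium aldolate 18 (not isolated)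
Conditions: LiN(iPr)2 (1.05 equiv), THF, −78 °C; 16, −78 °C; then 17, −78 °C
Reagents that add atoms: 3-phenylpropanal (16), O=CCCc1ccccc1; triethylsilyl trifluoromethanesulfonate (17), CC[Si](CC)(CC)OS(=O)(=O)C(F)(F)F
Why: Aldol addition of a β-lactone lithium enolate, which should take the aldehyde on the ring face opposite the C4 vinyl group and give the trans-3,4-disubstituted lactone (C7 set relative to C6), the aldolate being silylated cold before it can revert; both carbinol epimers are expected and both are used.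

Step 9
Reactants: 11 (3R,4S)-4-{5-bromo-2-[(triisopropylsilyl)oxy]phenyl}-6-methoxy-2-methylhex-5-yne-2,3-diol; 19 (3S,4R)-4-ethenyl-3-[(1RS)-3-phenyl-1-(triethylsilyloxy)propyl]oxetan-2-one
Product: 20 (3R,4S)-4-{5-bromo-2-[(triisopropylsilyl)oxy]phenyl}-2-hydroxy-6-methoxy-2-methylhex-5-yn-3-yl (2S,3R)-3-hydroxy-2-[(1RS)-3-phenyl-1-(triethylsilyloxy)propyl]pent-4-enoate
Conditions: 11, NaN(SiMe3)2 (1.0 equiv), THF, −78 °C; then 19, −78 → −50 °C; aq. NH4Cl at −78 °C
Reagents that add atoms: lactone 19 (fragment 2), O=C1O[C@H](C=C)[C@H]1C(O[Si](CC)(CC)CC)CCc1ccccc1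
Why: Acyl–oxygen cleavage of a strained β-lactone by a hard alkoxide (the secondary alkoxide of 11 is far more accessible than the tertiary one), which should make the hindered ester O1–C7a without coupling agent or acid and at the same time free only the C6 hydroxyl, C1' staying silylated.

Step 10
Reactants: 20 the hydroxy ester of step 9; 21 tert-butyldimethylsilyl trifluoromethanesulfonate; 17 triethylsilyl trifluoromethanesulfonate
Product: 23 (3R,4S)-4-{5-bromo-2-[(triisopropylsilyl)oxy]phenyl}-6-methoxy-2-methyl-2-[(triethylsilyl)oxy]hex-5-yn-3-yl (2R,3R)-3-[(tert-butyldimethylsilyl)oxy]-2-[(1RS)-3-phenyl-1-(triethylsilyloxy)propyl]pent-4-enoate, via mono-silyl ether 22 (not isolated)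
Conditions: 21 (1.2 equiv), 2,6-lutidine (5 equiv), CH2Cl2, −78 °C; then 17 (1.5 equiv), −78 → 0 °C
Reagents that add atoms: tert-butyldimethylsilyl trifluoromethanesulfonate (21), CC(C)(C)[Si](C)(C)OS(=O)(=O)C(F)(F)F; triethylsilyl trifluoromethanesulfonate (17), CC[Si](CC)(CC)OS(=O)(=O)C(F)(F)F
Why: Graded silylation with silyl triflates, in which the tert-butyldimethylsilyl triflate should take the secondary allylic hydroxyl at −78 °C and the smaller triethylsilyl triflate then caps the tertiary hydroxyl, excess base shielding the ynol ether from acid.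

Step 11
Reactants: 23 the fully silylated ester of step 10; 24 dibromomethane
Product: 25 (3R,4S)-4-{5-bromo-2-[(triisopropylsilyl)oxy]phenyl}-6-methoxy-2-methyl-2-[(triethylsilyl)oxy]hex-5-yn-3-yl (3R,4R)-4-[(tert-butyldimethylsilyl)oxy]-3-[(1RS)-3-phenyl-1-(triethylsilyloxy)propyl]hexa-1,5-dien-2-yl ether
Conditions: CH2Br2, Zn, PbCl2 (cat.), TiCl4, TMEDA, THF, 0 °C → rt; aq. K2CO3
Reagents that add atoms: dibromomethane (24), BrCBr
Why: Takai–Utimoto methylenation of an ester to the 2-alkoxy-1-alkene, the reagent type used for congested esters in polyether synthesis and one expected to leave the alkyne, the alkene, the silyl ethers and the aryl bromide alone (a benzoate ester in place of the bromide would be methylenated as well).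

Step 12
Reactants: 25 the enol ether dienyne of step 11
Product: 26 (2R,3R,6R,7R)-3-{5-bromo-2-[(triisopropylsilyl)oxy]phenyl}-6-[(tert-butyldimethylsilyl)oxy]-4-methoxy-7-[(1RS)-3-phenyl-1-(triethylsilyloxy)propyl]-2-{2-[(triethylsilyl)oxy]propan-2-yl}-2,3,6,7-tetrahydro-1-benzofuran
Conditions: RuCl2[1,3-bis(2-methylphenyl)imidazolidin-2-ylidene](=CH-C6H4-2-OiPr) (N-o-tolyl second-generation Hoveyda–Grubbs catalyst, 15 mol % in three portions), 2,6-dichloro-1,4-benzoquinone (20 mol %), toluene (5 mM), 80 °C, argon sparge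
Reagents that add atoms: none
Why: Proposed new method: a ruthenium alkylidene (the methylidene once the cycle runs) is taken up by the enol ether to give the alkoxycarbene Ru=C7a, a Fischer-type carbene that is the thermodynamic resting point for alkylidenes on this substrate; it adds across the ynol ether C3a≡C4 by [2+2] cycloaddition and cycloreversion, which forms C7a=C3a and moves ruthenium to C4 as a methoxy(vinyl)carbene, and this carbene engages the C5 vinyl group in the same way, which forms C4=C5 and releases Ru=CH2, the two terminal CH2 groups leaving together as ethene. The closest known reaction types are the tandem ring-closing metathesis of dienynes, the ring-closing enyne metathesis of alkynyl ethers and siloxyalkynes, and the enyne metathesis of ruthenium alkoxycarbenes derived from vinyl ethers; new is the start from an internal 2-alkoxy-1-alkene with the ynol ether as the carbene relay. The dihydrofuran ring closes in the 5-exo-dig enyne mode (C7a bonds to C3a, ruthenium leaves on the exocyclic C4) and the cyclohexadiene ring then closes as a six-membered ring-closing alkene metathesis (C4 bonds to C5). No stereocentre is formed, C2, C3, C6 and C7 being carried in unchanged, and the benzoquinone additive is there to stop ruthenium hydride from moving the alkenes or epimerising the allylic C7. The step needs the furan to close before the carbocycle and each carbene to react within its own molecule: the substrate secures the order because C4 and C5 could only close a nine-membered ring until C7a=C3a exists, whereas C7a and C3a are held 1,5 to each other by O1–C2–C3, and dilution secures the rest. The silylated C1' carbinol (in place of the ketone) keeps the 2-alkoxy-1-alkene out of conjugation and the aryl bromide (in place of the ester) is inert to the catalyst.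

Step 13
Reactants: 26 the bicyclic aryl bromide of step 12; 27 carbon monoxide; 28 methanol
Product: 29 methyl 3-[(2R,3R,6R,7R)-6-[(tert-butyldimethylsilyl)oxy]-4-methoxy-7-[(1RS)-3-phenyl-1-(triethylsilyloxy)propyl]-2-{2-[(triethylsilyl)oxy]propan-2-yl}-2,3,6,7-tetrahydro-1-benzofuran-3-yl]-4-[(triisopropylsilyl)oxy]benzoate
Conditions: Pd(OAc)2 (5 mol %), Xantphos (10 mol %), CO (1 atm), MeOH (10 equiv), Et3N (3 equiv), toluene, 70 °C
Reagents that add atoms: carbon monoxide (27), [C-]#[O+]; methanol (28), CO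
Why: Palladium-catalysed methoxycarbonylation of an aryl bromide (oxidative addition, CO insertion, methanolysis of the acylpalladium), run on the fully silylated compound before the base-sensitive β-oxy ketone exists.

Step 14
Reactants: 29 the silylated methyl ester of step 13
Product: 30 methyl 3-[(2R,3R,6R,7R)-6-[(tert-butyldimethylsilyl)oxy]-7-[(1RS)-1-hydroxy-3-phenylpropyl]-2-(2-hydroxypropan-2-yl)-4-methoxy-2,3,6,7-tetrahydro-1-benzofuran-3-yl]-4-[(triisopropylsilyl)oxy]benzoate
Conditions: HF·pyridine, pyridine, THF, 0 °C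
Reagents that add atoms: none
Why: Buffered HF·pyridine should cleave the two triethylsilyl ethers far faster than the secondary tert-butyldimethylsilyl ether or the aryl triisopropylsilyl ether, so that C1'–OH and the tertiary hydroxyl are freed while C6–O stays protected and the dienol ether is spared by the pyridine buffer.

Step 15
Reactants: 30 the diol of step 14
Product: 31 methyl 3-[(2R,3R,6R,7R)-6-[(tert-butyldimethylsilyl)oxy]-2-(2-hydroxypropan-2-yl)-4-methoxy-7-(3-phenylpropanoyl)-2,3,6,7-tetrahydro-1-benzofuran-3-yl]-4-[(triisopropylsilyl)oxy]benzoate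
Conditions: Dess–Martin periodinane (1.5 equiv), pyridine, CH2Cl2, 0 °C
Reagents that add atoms: none
Why: Dess–Martin oxidation of the secondary carbinol to the C1' ketone under buffered, non-basic conditions, both C1' epimers converging on one ketone, the tertiary hydroxyl being inert and C6–O being silylated so that no dienone (and hence no phenol) can form.

Step 16
Reactants: 31 the silylated ketone of step 15
Product: 32 methyl 4-hydroxy-3-[(2R,3R,6R,7R)-6-hydroxy-2-(2-hydroxypropan-2-yl)-4-methoxy-7-(3-phenylpropanoyl)-2,3,6,7-tetrahydro-1-benzofuran-3-yl]benzoate (target)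
Conditions: Bu4NF (3 equiv), AcOH (3 equiv), THF, 0 °C → rt
Reagents that add atoms: none
Why: Fluoride cleavage of the aryl triisopropylsilyl ether and the secondary tert-butyldimethylsilyl ether, buffered with acetic acid so that the liberated β-hydroxy ketone is not exposed to base that could epimerise C7 or eliminate the C6 hydroxyl towards the arene.

**Compound list**

1 | 5-bromo-2-hydroxybenzaldehyde | O=Cc1cc(Br)ccc1O | starting material
2 | chlorotri(propan-2-yl)silane | CC(C)[Si](Cl)(C(C)C)C(C)C | starting material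
3 | 5-bromo-2-[(triisopropylsilyl)oxy]benzaldehyde | O=Cc1cc(Br)ccc1O[Si](C(C)C)(C(C)C)C(C)C | intermediate
4 | methyl 2-[bis(2,2,2-trifluoroethoxy)phosphoryl]acetate | COC(=O)CP(=O)(OCC(F)(F)F)OCC(F)(F)F | starting material
5 | methyl (2Z)-3-{5-bromo-2-[(triisopropylsilyl)oxy]phenyl}prop-2-enoate | COC(=O)/C=C\c1cc(Br)ccc1O[Si](C(C)C)(C(C)C)C(C)C | intermediate
6 | sodium hypochlorite | [Na+].[O-]Cl | starting material
7 | methyl (2R,3R)-3-{5-bromo-2-[(triisopropylsilyl)oxy]phenyl}oxirane-2-carboxylate (cis) | CC(C)[Si](Oc1ccc(Br)cc1[C@@H]2[C@@H](O2)C(=O)OC)(C(C)C)C(C)C | intermediate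
8 | methylmagnesium bromide | C[Mg]Br | starting material
9 | 2-[(2R,3R)-3-{5-bromo-2-[(triisopropylsilyl)oxy]phenyl}oxiran-2-yl]propan-2-ol | CC(C)[Si](Oc1ccc(Br)cc1[C@@H]2[C@@H](O2)C(C)(C)O)(C(C)C)C(C)C | intermediate
10 | 2-chloro-1,1-dimethoxyethane | COC(CCl)OC | starting material
11 | (3R,4S)-4-{5-bromo-2-[(triisopropylsilyl)oxy]phenyl}-6-methoxy-2-methylhex-5-yne-2,3-diol | CC(C)[Si](Oc1ccc(Br)cc1[C@@H]([C@@H](O)C(C)(C)O)C#COC)(C(C)C)C(C)C | intermediate
12 | ethyl (3S)-3-hydroxypent-4-enoate | CCOC(=O)C[C@H](O)C=C | starting material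
13 | lithium hydroxide | [Li+].[OH-] | starting material
14 | (3S)-3-hydroxypent-4-enoic acid | OC(=O)C[C@H](O)C=C | intermediate
15 | (4S)-4-ethenyloxetan-2-one | O=C1O[C@H](C=C)C1 | intermediate
16 | 3-phenylpropanal | O=CCCc1ccccc1 | starting material
17 | triethylsilyl trifluoromethanesulfonate | CC[Si](CC)(CC)OS(=O)(=O)C(F)(F)F | starting material
18 | lithium aldolate: lithium alkoxide of (3R,4R)-4-ethenyl-3-[(1RS)-1-hydroxy-3-phenylpropyl]oxetan-2-one (not isolated) | O=C1O[C@H](C=C)[C@H]1C([O-])CCc1ccccc1.[Li+] | intermediate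
19 | (3S,4R)-4-ethenyl-3-[(1RS)-3-phenyl-1-(triethylsilyloxy)propyl]oxetan-2-one (trans; epimers at the silyloxy carbon) | O=C1O[C@H](C=C)[C@H]1C(O[Si](CC)(CC)CC)CCc1ccccc1 | intermediate
20 | (3R,4S)-4-{5-bromo-2-[(triisopropylsilyl)oxy]phenyl}-2-hydroxy-6-methoxy-2-methylhex-5-yn-3-yl (2S,3R)-3-hydroxy-2-[(1RS)-3-phenyl-1-(triethylsilyloxy)propyl]pent-4-enoate | O=C(O[C@H]([C@H](c1cc(Br)ccc1O[Si](C(C)C)(C(C)C)C(C)C)C#COC)C(C)(C)O)[C@H](C(O[Si](CC)(CC)CC)CCc1ccccc1)[C@H](O)C=C | intermediate
21 | tert-butyldimethylsilyl trifluoromethanesulfonate | CC(C)(C)[Si](C)(C)OS(=O)(=O)C(F)(F)F | starting material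
22 | (3R,4S)-4-{5-bromo-2-[(triisopropylsilyl)oxy]phenyl}-2-hydroxy-6-methoxy-2-methylhex-5-yn-3-yl (2R,3R)-3-[(tert-butyldimethylsilyl)oxy]-2-[(1RS)-3-phenyl-1-(triethylsilyloxy)propyl]pent-4-enoate (not isolated) | O=C(O[C@H]([C@H](c1cc(Br)ccc1O[Si](C(C)C)(C(C)C)C(C)C)C#COC)C(C)(C)O)[C@H](C(O[Si](CC)(CC)CC)CCc1ccccc1)[C@H](O[Si](C)(C)C(C)(C)C)C=C | intermediate
23 | (3R,4S)-4-{5-bromo-2-[(triisopropylsilyl)oxy]phenyl}-6-methoxy-2-methyl-2-[(triethylsilyl)oxy]hex-5-yn-3-yl (2R,3R)-3-[(tert-butyldimethylsilyl)oxy]-2-[(1RS)-3-phenyl-1-(triethylsilyloxy)propyl]pent-4-enoate | O=C(O[C@H]([C@H](c1cc(Br)ccc1O[Si](C(C)C)(C(C)C)C(C)C)C#COC)C(C)(C)O[Si](CC)(CC)CC)[C@H](C(O[Si](CC)(CC)CC)CCc1ccccc1)[C@H](O[Si](C)(C)C(C)(C)C)C=C | intermediate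
24 | dibromomethane | BrCBr | starting material
25 | (3R,4S)-4-{5-bromo-2-[(triisopropylsilyl)oxy]phenyl}-6-methoxy-2-methyl-2-[(triethylsilyl)oxy]hex-5-yn-3-yl (3R,4R)-4-[(tert-butyldimethylsilyl)oxy]-3-[(1RS)-3-phenyl-1-(triethylsilyloxy)propyl]hexa-1,5-dien-2-yl ether | C=C(O[C@H]([C@H](c1cc(Br)ccc1O[Si](C(C)C)(C(C)C)C(C)C)C#COC)C(C)(C)O[Si](CC)(CC)CC)[C@H](C(O[Si](CC)(CC)CC)CCc1ccccc1)[C@H](O[Si](C)(C)C(C)(C)C)C=C | intermediate
26 | (2R,3R,6R,7R)-3-{5-bromo-2-[(triisopropylsilyl)oxy]phenyl}-6-[(tert-butyldimethylsilyl)oxy]-4-methoxy-7-[(1RS)-3-phenyl-1-(triethylsilyloxy)propyl]-2-{2-[(triethylsilyl)oxy]propan-2-yl}-2,3,6,7-tetrahydro-1-benzofuran | Brc1ccc(O[Si](C(C)C)(C(C)C)C(C)C)c([C@@H]2C3=C(O[C@H]2C(C)(C)O[Si](CC)(CC)CC)[C@H](C(O[Si](CC)(CC)CC)CCc2ccccc2)[C@H](O[Si](C)(C)C(C)(C)C)C=C3OC)c1 | intermediate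
27 | carbon monoxide | [C-]#[O+] | starting material
28 | methanol | CO | starting material
29 | methyl 3-[(2R,3R,6R,7R)-6-[(tert-butyldimethylsilyl)oxy]-4-methoxy-7-[(1RS)-3-phenyl-1-(triethylsilyloxy)propyl]-2-{2-[(triethylsilyl)oxy]propan-2-yl}-2,3,6,7-tetrahydro-1-benzofuran-3-yl]-4-[(triisopropylsilyl)oxy]benzoate | COC(=O)c1ccc(O[Si](C(C)C)(C(C)C)C(C)C)c([C@@H]2C3=C(O[C@H]2C(C)(C)O[Si](CC)(CC)CC)[C@H](C(O[Si](CC)(CC)CC)CCc2ccccc2)[C@H](O[Si](C)(C)C(C)(C)C)C=C3OC)c1 | intermediate
30 | methyl 3-[(2R,3R,6R,7R)-6-[(tert-butyldimethylsilyl)oxy]-7-[(1RS)-1-hydroxy-3-phenylpropyl]-2-(2-hydroxypropan-2-yl)-4-methoxy-2,3,6,7-tetrahydro-1-benzofuran-3-yl]-4-[(triisopropylsilyl)oxy]benzoate | COC(=O)c1ccc(O[Si](C(C)C)(C(C)C)C(C)C)c([C@@H]2C3=C(O[C@H]2C(C)(C)O)[C@H](C(O)CCc2ccccc2)[C@H](O[Si](C)(C)C(C)(C)C)C=C3OC)c1 | intermediate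
31 | methyl 3-[(2R,3R,6R,7R)-6-[(tert-butyldimethylsilyl)oxy]-2-(2-hydroxypropan-2-yl)-4-methoxy-7-(3-phenylpropanoyl)-2,3,6,7-tetrahydro-1-benzofuran-3-yl]-4-[(triisopropylsilyl)oxy]benzoate | COC(=O)c1ccc(O[Si](C(C)C)(C(C)C)C(C)C)c([C@@H]2C3=C(O[C@H]2C(C)(C)O)[C@H](C(=O)CCc2ccccc2)[C@H](O[Si](C)(C)C(C)(C)C)C=C3OC)c1 | intermediate
32 | methyl 4-hydroxy-3-[(2R,3R,6R,7R)-6-hydroxy-2-(2-hydroxypropan-2-yl)-4-methoxy-7-(3-phenylpropanoyl)-2,3,6,7-tetrahydro-1-benzofuran-3-yl]benzoate | COC(=O)c1ccc(O)c([C@@H]2C3=C(O[C@H]2C(C)(C)O)[C@H](C(=O)CCc2ccccc2)[C@H](O)C=C3OC)c1 | target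

**Count**

Total steps: 16. Longest linear sequence: 13 steps (steps 1 to 5, then 9 to 16, from 5-bromo-2-hydroxybenzaldehyde).

**Steps most likely to fail**

First, step 12 (the proposed new method). The ruthenium carbene may fail to reach the congested enol ether carbon C7a. Alternatively, methylidene may add to the ynol ether first and release an open-chain 2-methoxy-1,3-diene whose closure to the tetrasubstituted C7a=C3a alkene is slow, or ruthenium hydrides may move the alkenes. The fallback uses known reaction types and sets out from 25. PtCl2 (5 mol %) in toluene at 80 °C should bring about the metathesis-type skeletal rearrangement of the 1,6-enyne formed by the enol ether and the ynol ether (alkyne activation by the metal, attack of the enol ether, cyclopropyl carbene, 1-vinylcycloalkene). This gives the monocyclic 2,3-dihydrofuran F1, which has C7a=C3a in the ring and a 1-methoxyethenyl group on C3a. Ordinary ring-closing alkene metathesis of F1 with the second-generation Grubbs catalyst RuCl2(H2IMes)(PCy3)(=CHPh) in CH2Cl2 at 40 °C then joins that group to the C5 vinyl group and returns to the route at 26.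

Second, step 9. Acylation of the hindered alkoxide may be slow enough for the opened β-alkoxide ester to fragment by retro-aldol cleavage, for the triethylsilyl group to migrate from O–C1' to the new C6 alkoxide, or for the alkoxide to attack the allylic C–O carbon of the lactone. The fallback sets out from 19 and uses a conventional esterification. LiOH in THF–H2O at 0 °C opens the lactone to the hydroxy acid F2. Silyl triflate 21 with 2,6-lutidine gives the silyl ether silyl ester F3, whose silyl ester is cleaved with K2CO3 in MeOH–THF–H2O to the acid F4. 2,4,6-Trichlorobenzoyl chloride and Et3N give the mixed anhydride F5, which acylates the secondary hydroxyl of 11 with DMAP in toluene (Yamaguchi esterification). The product is 22, where the fallback rejoins the route; 22 is then triethylsilylated as in the second half of step 10.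

Third, step 11. Methylenation of an ester that is branched on both sides may stop short, or the titanium Lewis acid may degrade the ynol ether before the carbonyl reacts. The fallback sets out from 23 and changes the enol ether that is carried into the cascade. Alkylidenation with 1,1-dibromoethane in place of dibromomethane (Zn, PbCl2, TiCl4, TMEDA, THF), the alkylidenation variant that is commonly the more effective one on esters, should give the (Z)-ethylidene enol ether F6. F6 enters the cascade of step 12 unchanged in design (propene leaves in place of ethene), and the route is rejoined at 26.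

**Further compounds**

F1 | step 12 | (2R,3R)-3-{5-bromo-2-[(triisopropylsilyl)oxy]phenyl}-4-(1-methoxyethenyl)-2-{2-[(triethylsilyl)oxy]propan-2-yl}-5-[(3RS,4R,5R)-5-[(tert-butyldimethylsilyl)oxy]-1-phenyl-3-(triethylsilyloxy)hept-6-en-4-yl]-2,3-dihydrofuran | Brc1ccc(O[Si](C(C)C)(C(C)C)C(C)C)c([C@@H]2C(C(=C)OC)=C(O[C@H]2C(C)(C)O[Si](CC)(CC)CC)[C@H](C(O[Si](CC)(CC)CC)CCc2ccccc2)[C@H](O[Si](C)(C)C(C)(C)C)C=C)c1
F2 | step 9 | (2S,3R)-3-hydroxy-2-[(1RS)-3-phenyl-1-(triethylsilyloxy)propyl]pent-4-enoic acid | OC(=O)[C@H](C(O[Si](CC)(CC)CC)CCc1ccccc1)[C@H](O)C=C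
F3 | step 9 | tert-butyldimethylsilyl (2R,3R)-3-[(tert-butyldimethylsilyl)oxy]-2-[(1RS)-3-phenyl-1-(triethylsilyloxy)propyl]pent-4-enoate | CC(C)(C)[Si](C)(C)OC(=O)[C@H](C(O[Si](CC)(CC)CC)CCc1ccccc1)[C@H](O[Si](C)(C)C(C)(C)C)C=C
F4 | step 9 | (2R,3R)-3-[(tert-butyldimethylsilyl)oxy]-2-[(1RS)-3-phenyl-1-(triethylsilyloxy)propyl]pent-4-enoic acid | OC(=O)[C@H](C(O[Si](CC)(CC)CC)CCc1ccccc1)[C@H](O[Si](C)(C)C(C)(C)C)C=C
F5 | step 9 | mixed anhydride of F4 with 2,4,6-trichlorobenzoic acid | O=C(OC(=O)[C@H](C(O[Si](CC)(CC)CC)CCc1ccccc1)[C@H](O[Si](C)(C)C(C)(C)C)C=C)c1c(Cl)cc(Cl)cc1Cl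
F6 | step 11 | (3R,4S)-4-{5-bromo-2-[(triisopropylsilyl)oxy]phenyl}-6-methoxy-2-methyl-2-[(triethylsilyl)oxy]hex-5-yn-3-yl (2Z,4R,5R)-5-[(tert-butyldimethylsilyl)oxy]-4-[(1RS)-3-phenyl-1-(triethylsilyloxy)propyl]hepta-2,6-dien-3-yl ether | C/C=C(\O[C@H]([C@H](c1cc(Br)ccc1O[Si](C(C)C)(C(C)C)C(C)C)C#COC)C(C)(C)O[Si](CC)(CC)CC)[C@H](C(O[Si](CC)(CC)CC)CCc1ccccc1)[C@H](O[Si](C)(C)C(C)(C)C)C=C
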